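The target is opened at the C5–C6 bond: C6 is a secondary allylic carbinol attached to C5, the β-carbon of the cyclopentenone (C3=O, C4=C5) that is fused to the seven-membered ring. Reading that bond as an alkenylmetal–aldehyde union, one Nozaki–Hiyama–Kishi reaction forms C5–C6, closes the seven-membered ring, creates the C6 stereocentre and releases the natural product with both esters and the C1 hydroxyl already in place. Its precursor is an acyclic C6 aldehyde (C7 acetoxyisopropyl, C8 angelate, C10 methyl) hanging from C1 of a 4-hydroxy-3-iodo-2-methylcyclopentenone, assembled by ketone crotylation and an auxiliary-controlled aldol.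

Key step: step 15

Numbering used: C1 fusion carbinol, C2 CH2, C3 ketone, C4 methyl-bearing alkene carbon, C5 fusion alkene carbon, C6 carbinol, C7 (carries C11, the acetoxyisopropyl carbon), C8 angelate carbon, C9 CH2, C10 methyl-bearing carbon. "Ring unit A" in the names below is (1R,4R)-4-(tert-butyldimethylsilyloxy)-2-iodo-3-methyl-1-(triethylsilyloxy)cyclopent-2-en-1-yl (its C1 is C1 of the target, its C4 is C3).

Assumption (step 3): in the chair-like crotyl transfer, boron binds the carbonyl lone pair remote from iodine, so the iodoalkenyl arm is pseudo-equatorial; the (Z)-crotyl reagent is chosen on that basis.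

Step 1
Reactants: 1 (R)-4-(tert-butyldimethylsilyloxy)cyclopent-2-en-1-one
Product: 3 (R)-4-(tert-butyldimethylsilyloxy)-3-methylcyclopent-2-en-1-one, via trimethylsilyl enol ether 2 (not isolated)
Conditions: MeMgBr, CuBr·SMe2 (cat.), TMSCl, THF, −78 °C; then Pd(OAc)2, MeCN, rt
Reagents that add atoms: methylmagnesium bromide, C[Mg]Br
Why: Copper-catalysed conjugate addition (anti to the silyloxy group, trapped as silyl enol ether 2) followed by Saegusa–Ito dehydrogenation should return the enone with the future C4 methyl group in place, the silyloxy stereocentre (future C3, R) being untouched.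

Step 2
Reactants: 3 (R)-4-(tert-butyldimethylsilyloxy)-3-methylcyclopent-2-en-1-one
Product: 4 (R)-4-(tert-butyldimethylsilyloxy)-2-iodo-3-methylcyclopent-2-en-1-one
Conditions: I2, pyridine, DMAP (cat.), CH2Cl2, 0 °C → rt
Reagents that add atoms: iodine, II
Why: Amine-mediated α-iodination of the enone (conjugate addition of the amine, iodination of the enolate, elimination) puts iodine on the future C5 while the carbonyl carbon is still the future C1, so the position of the halide involves no regiochemical choice.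

Step 3
Reactants: 4 (R)-4-(tert-butyldimethylsilyloxy)-2-iodo-3-methylcyclopent-2-en-1-one; 5 potassium (Z)-but-2-en-1-yltrifluoroborate
Product: 6 (1R,4R)-1-[(2S)-but-3-en-2-yl]-4-(tert-butyldimethylsilyloxy)-2-iodo-3-methylcyclopent-2-en-1-ol
Conditions: BF3·OEt2, CH2Cl2, −78 → −40 °C
Reagents that add atoms: none
Why: Lewis-acid-promoted crotylboration of a ketone through a Zimmerman–Traxler chair: addition anti to the silyloxy group should set C1 (hydroxyl cis to the silyl ether), and with the iodoalkenyl arm pseudo-equatorial the axial methyl group of the (Z)-crotyl unit should set C10 as S.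

Step 4
Reactants: 6 (1R,4R)-1-[(2S)-but-3-en-2-yl]-4-(tert-butyldimethylsilyloxy)-2-iodo-3-methylcyclopent-2-en-1-ol
Product: 7 (1R,4R)-1-[(2S)-but-3-en-2-yl]-4-(tert-butyldimethylsilyloxy)-2-iodo-3-methyl-1-(triethylsilyloxy)cyclopent-2-ene
Conditions: TESOTf, 2,6-lutidine, CH2Cl2, −78 → 0 °C
Reagents that add atoms: triethylsilyl trifluoromethanesulfonate, CC[Si](CC)(CC)OS(=O)(=O)C(F)(F)F
Why: Silylation of the hindered tertiary alcohol with a silyl triflate (standard protection) prevents lactol formation with the C8 aldehyde made later and touches no stereocentre.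

Step 5
Reactants: 7 (1R,4R)-1-[(2S)-but-3-en-2-yl]-4-(tert-butyldimethylsilyloxy)-2-iodo-3-methyl-1-(triethylsilyloxy)cyclopent-2-ene
Product: 9 (3S)-3-(ring unit A)butan-1-ol, via B-alkyl-9-BBN adduct 8 (not isolated)
Conditions: 9-BBN, THF, 0 °C → rt; then NaOH, H2O2, 0 °C
Reagents that add atoms: hydrogen peroxide, OO
Why: Anti-Markovnikov hydroboration–oxidation of the monosubstituted alkene should give the primary C8 alcohol, the tetrasubstituted iodoalkene being inert to the bulky borane.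

Step 6
Reactants: 9 (3S)-3-(ring unit A)butan-1-ol
Product: 10 (3S)-3-(ring unit A)butanal
Conditions: Dess–Martin periodinane, NaHCO3, CH2Cl2, rt
Reagents that add atoms: none
Why: Dess–Martin oxidation of a primary alcohol to the aldehyde under buffered conditions that leave the silyl ethers and the alkenyl iodide alone.

Step 7
Reactants: 11 3-(tert-butyldimethylsilyloxy)propanoic acid; 12 (S)-4-benzyloxazolidin-2-one
Product: 14 (S)-4-benzyl-3-[3-(tert-butyldimethylsilyloxy)propanoyl]oxazolidin-2-one, via mixed pivalic anhydride 13 (not isolated)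
Conditions: PivCl, Et3N, THF, −20 °C; then LiCl, 12, rt
Reagents that add atoms: none
Why: N-Acylation of the oxazolidinone through a mixed anhydride with LiCl/Et3N activation is a standard imide synthesis that needs no strong base.

Step 8
Reactants: 10 (3S)-3-(ring unit A)butanal; 14 (S)-4-benzyl-3-[3-(tert-butyldimethylsilyloxy)propanoyl]oxazolidin-2-one
Product: 16 (S)-4-benzyl-3-[(2S,3R,5S)-2-(tert-butyldimethylsilyloxymethyl)-3-hydroxy-5-(ring unit A)hexanoyl]oxazolidin-2-one, via dibutylboron (Z)-enolate 15 (not isolated)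
Conditions: Bu2BOTf, i-Pr2NEt, CH2Cl2, 0 °C; 10, −78 → 0 °C; pH 7 buffer, MeOH, H2O2
Reagents that add atoms: none
Why: Evans syn-aldol reaction: the (Z)-boron enolate should react through a chair on the face opposite the benzyl group, setting C7 and C8 under auxiliary control, with the imide carbonyl as the future C11 and the silyloxymethyl group as the future C6.

Step 9
Reactants: 16 (S)-4-benzyl-3-[(2S,3R,5S)-2-(tert-butyldimethylsilyloxymethyl)-3-hydroxy-5-(ring unit A)hexanoyl]oxazolidin-2-one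
Product: 17 methyl (2S,3R,5S)-2-(tert-butyldimethylsilyloxymethyl)-3-hydroxy-5-(ring unit A)hexanoate
Conditions: MeOMgBr (cat., from MeMgBr in MeOH), MeOH/CH2Cl2, 0 °C
Reagents that add atoms: methanol, CO
Why: Magnesium methoxide transesterification cleaves the exocyclic acyl–nitrogen bond and returns the auxiliary under conditions too mild for retro-aldol cleavage or epimerisation at C7.

Step 10
Reactants: 17 methyl (2S,3R,5S)-2-(tert-butyldimethylsilyloxymethyl)-3-hydroxy-5-(ring unit A)hexanoate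
Product: 18 (3S,4R,6S)-3-(tert-butyldimethylsilyloxymethyl)-2-methyl-6-(ring unit A)heptane-2,4-diol
Conditions: MeMgBr (excess), CeCl3, THF, −78 → 0 °C
Reagents that add atoms: methylmagnesium bromide, C[Mg]Br
Why: Double Grignard addition to the ester builds the C11 dimethyl carbinol; with the cerium additive addition should outrun enolisation, so C7 keeps its configuration.

Step 11
Reactants: 18 (3S,4R,6S)-3-(tert-butyldimethylsilyloxymethyl)-2-methyl-6-(ring unit A)heptane-2,4-diol; 19 angelic acid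
Product: 21 (3S,4R,6S)-3-(tert-butyldimethylsilyloxymethyl)-2-hydroxy-2-methyl-6-(ring unit A)heptan-4-yl (Z)-2-methylbut-2-enoate, via mixed trichlorobenzoic anhydride 20 (not isolated)
Conditions: 19, 2,4,6-trichlorobenzoyl chloride, Et3N, toluene, rt; then 18, 75 °C
Reagents that add atoms: none
Why: Yamaguchi-type esterification through the mixed anhydride, run without DMAP, should acylate the secondary C8 hydroxyl in preference to the tertiary one and keep the (Z)-geometry of the angelate.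

Step 12
Reactants: 21 (3S,4R,6S)-3-(tert-butyldimethylsilyloxymethyl)-2-hydroxy-2-methyl-6-(ring unit A)heptan-4-yl (Z)-2-methylbut-2-enoate
Product: 22 (3S,4R,6S)-2-acetoxy-3-(tert-butyldimethylsilyloxymethyl)-2-methyl-6-(ring unit A)heptan-4-yl (Z)-2-methylbut-2-enoate
Conditions: Ac2O, DMAP, Et3N, CH2Cl2, rt → 40 °C
Reagents that add atoms: acetic anhydride, CC(=O)OC(C)=O
Why: DMAP-catalysed acyl transfer acetylates the tertiary C11 alcohol, the only free hydroxyl group left in 21.

Step 13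
Reactants: 22 (3S,4R,6S)-2-acetoxy-3-(tert-butyldimethylsilyloxymethyl)-2-methyl-6-(ring unit A)heptan-4-yl (Z)-2-methylbut-2-enoate
Product: 23 (3S,4R,6S)-2-acetoxy-6-[(1R,4R)-1,4-dihydroxy-2-iodo-3-methylcyclopent-2-en-1-yl]-3-(hydroxymethyl)-2-methylheptan-4-yl (Z)-2-methylbut-2-enoate
Conditions: HF·pyridine, pyridine, THF, 0 °C → rt
Reagents that add atoms: none
Why: Fluoride-mediated cleavage of all three silyl ethers under buffered, mildly acidic conditions should leave both esters in place and disfavour acyl migration to the freed primary hydroxyl.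

Step 14
Reactants: 23 (3S,4R,6S)-2-acetoxy-6-[(1R,4R)-1,4-dihydroxy-2-iodo-3-methylcyclopent-2-en-1-yl]-3-(hydroxymethyl)-2-methylheptan-4-yl (Z)-2-methylbut-2-enoate
Product: 24 (3S,4R,6S)-2-acetoxy-3-formyl-6-[(1R)-1-hydroxy-2-iodo-3-methyl-4-oxocyclopent-2-en-1-yl]-2-methylheptan-4-yl (Z)-2-methylbut-2-enoate
Conditions: Dess–Martin periodinane (excess), NaHCO3, CH2Cl2, 0 °C → rt; used crude
Reagents that add atoms: none
Why: One Dess–Martin oxidation converts the C3 allylic alcohol into the β-iodoenone and the C6 primary alcohol into the aldehyde, the tertiary C1 hydroxyl being inert; the buffer limits β-elimination of the acyloxy groups.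

Step 15
Reactants: 24 (3S,4R,6S)-2-acetoxy-3-formyl-6-[(1R)-1-hydroxy-2-iodo-3-methyl-4-oxocyclopent-2-en-1-yl]-2-methylheptan-4-yl (Z)-2-methylbut-2-enoate
Product: 26 (1R,6R,7S,8R,10S)-11-acetoxy-1,6-dihydroxy-3-oxoguai-4-en-8-yl (Z)-2-methylbut-2-enoate (CNP0273287.1), via alkenylchromium dichloride 25 (not isolated)
Conditions: CrCl2 (excess), NiCl2 (cat.), degassed DMSO, rt, high dilution (slow addition of 24)
Reagents that add atoms: none
Why: Zerovalent nickel, generated from NiCl2 by CrCl2, inserts into the C5–I bond, transmetalation gives alkenylchromium 25 (trivalent chromium), and this adds to the C6 aldehyde to give the alcohol on work-up. This is the Nozaki–Hiyama–Kishi alkenyl halide–aldehyde coupling run intramolecularly, a standard medium-ring closure that tolerates free hydroxyl groups, esters and ketones. The seven-membered ring closes in the 7-exo-trig mode; the rigid five-membered ring fixes the metal-bearing C5 next to C1, so the chain that starts at C1 reaches it without strain. The new C6 stereocentre is controlled by C7 in a Felkin–Anh arrangement: the acetoxyisopropyl group lies anti to the incoming C5 and the ring-forming C8 branch sits next to the carbonyl oxygen, which places the C6 hydroxyl cis to the C7 substituent. The step needs chemoselectivity for the aldehyde over the ketone, the esters and β-elimination, which the non-basic, aldehyde-selective organochromium reagent and high dilution should secure.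

Compound list
1 | (R)-4-(tert-butyldimethylsilyloxy)cyclopent-2-en-1-one | O=C1C[C@@H](O[Si](C)(C)C(C)(C)C)C=C1 | starting material
2 | (3R,4R)-4-(tert-butyldimethylsilyloxy)-3-methyl-1-(trimethylsilyloxy)cyclopent-1-ene | C[Si](C)(C)OC1=C[C@@H](C)[C@H](O[Si](C)(C)C(C)(C)C)C1 | intermediate
3 | (R)-4-(tert-butyldimethylsilyloxy)-3-methylcyclopent-2-en-1-one | O=C1C[C@@H](O[Si](C)(C)C(C)(C)C)C(C)=C1 | intermediate
4 | (R)-4-(tert-butyldimethylsilyloxy)-2-iodo-3-methylcyclopent-2-en-1-one | O=C1C[C@@H](O[Si](C)(C)C(C)(C)C)C(C)=C1I | intermediate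
5 | potassium (Z)-but-2-en-1-yltrifluoroborate | C/C=C\C[B-](F)(F)F.[K+] | starting material
6 | (1R,4R)-1-[(2S)-but-3-en-2-yl]-4-(tert-butyldimethylsilyloxy)-2-iodo-3-methylcyclopent-2-en-1-ol | C=C[C@H](C)[C@]1(O)C[C@@H](O[Si](C)(C)C(C)(C)C)C(C)=C1I | intermediate
7 | (1R,4R)-1-[(2S)-but-3-en-2-yl]-4-(tert-butyldimethylsilyloxy)-2-iodo-3-methyl-1-(triethylsilyloxy)cyclopent-2-ene | C=C[C@H](C)[C@]1(O[Si](CC)(CC)CC)C[C@@H](O[Si](C)(C)C(C)(C)C)C(C)=C1I | intermediate
8 | 9-[(3S)-3-(ring unit A)butyl]-9-borabicyclo[3.3.1]nonane | B1(CC[C@H](C)[C@]2(O[Si](CC)(CC)CC)C[C@@H](O[Si](C)(C)C(C)(C)C)C(C)=C2I)C2CCCC1CCC2 | intermediate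
9 | (3S)-3-(ring unit A)butan-1-ol | OCC[C@H](C)[C@]1(O[Si](CC)(CC)CC)C[C@@H](O[Si](C)(C)C(C)(C)C)C(C)=C1I | intermediate
10 | (3S)-3-(ring unit A)butanal | O=CC[C@H](C)[C@]1(O[Si](CC)(CC)CC)C[C@@H](O[Si](C)(C)C(C)(C)C)C(C)=C1I | intermediate
11 | 3-(tert-butyldimethylsilyloxy)propanoic acid | CC(C)(C)[Si](C)(C)OCCC(=O)O | starting material
12 | (S)-4-benzyloxazolidin-2-one | O=C1N[C@@H](Cc2ccccc2)CO1 | starting material
13 | 3-(tert-butyldimethylsilyloxy)propanoic pivalic anhydride | CC(C)(C)[Si](C)(C)OCCC(=O)OC(=O)C(C)(C)C | intermediate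
14 | (S)-4-benzyl-3-[3-(tert-butyldimethylsilyloxy)propanoyl]oxazolidin-2-one | CC(C)(C)[Si](C)(C)OCCC(=O)N1[C@@H](Cc2ccccc2)COC1=O | intermediate
15 | dibutylboron (Z)-enolate of 14 | CCCCB(CCCC)O/C(=C\CO[Si](C)(C)C(C)(C)C)N1[C@@H](Cc2ccccc2)COC1=O | intermediate
16 | (S)-4-benzyl-3-[(2S,3R,5S)-2-(tert-butyldimethylsilyloxymethyl)-3-hydroxy-5-(ring unit A)hexanoyl]oxazolidin-2-one | CC(C)(C)[Si](C)(C)OC[C@H](C(=O)N1[C@@H](Cc2ccccc2)COC1=O)[C@H](O)C[C@H](C)[C@]1(O[Si](CC)(CC)CC)C[C@@H](O[Si](C)(C)C(C)(C)C)C(C)=C1I | intermediate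
17 | methyl (2S,3R,5S)-2-(tert-butyldimethylsilyloxymethyl)-3-hydroxy-5-(ring unit A)hexanoate | CC(C)(C)[Si](C)(C)OC[C@H](C(=O)OC)[C@H](O)C[C@H](C)[C@]1(O[Si](CC)(CC)CC)C[C@@H](O[Si](C)(C)C(C)(C)C)C(C)=C1I | intermediate
18 | (3S,4R,6S)-3-(tert-butyldimethylsilyloxymethyl)-2-methyl-6-(ring unit A)heptane-2,4-diol | CC(C)(C)[Si](C)(C)OC[C@H](C(C)(C)O)[C@H](O)C[C@H](C)[C@]1(O[Si](CC)(CC)CC)C[C@@H](O[Si](C)(C)C(C)(C)C)C(C)=C1I | intermediate
19 | angelic acid, (Z)-2-methylbut-2-enoic acid | C/C=C(/C)C(=O)O | starting material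
20 | (Z)-2-methylbut-2-enoic 2,4,6-trichlorobenzoic anhydride | C/C=C(/C)C(=O)OC(=O)c1c(Cl)cc(Cl)cc1Cl | intermediate
21 | (3S,4R,6S)-3-(tert-butyldimethylsilyloxymethyl)-2-hydroxy-2-methyl-6-(ring unit A)heptan-4-yl (Z)-2-methylbut-2-enoate | CC(C)(C)[Si](C)(C)OC[C@H](C(C)(C)O)[C@H](OC(=O)/C(C)=C\C)C[C@H](C)[C@]1(O[Si](CC)(CC)CC)C[C@@H](O[Si](C)(C)C(C)(C)C)C(C)=C1I | intermediate
22 | (3S,4R,6S)-2-acetoxy-3-(tert-butyldimethylsilyloxymethyl)-2-methyl-6-(ring unit A)heptan-4-yl (Z)-2-methylbut-2-enoate | CC(C)(C)[Si](C)(C)OC[C@H](C(C)(C)OC(C)=O)[C@H](OC(=O)/C(C)=C\C)C[C@H](C)[C@]1(O[Si](CC)(CC)CC)C[C@@H](O[Si](C)(C)C(C)(C)C)C(C)=C1I | intermediate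
23 | (3S,4R,6S)-2-acetoxy-6-[(1R,4R)-1,4-dihydroxy-2-iodo-3-methylcyclopent-2-en-1-yl]-3-(hydroxymethyl)-2-methylheptan-4-yl (Z)-2-methylbut-2-enoate | OC[C@H](C(C)(C)OC(C)=O)[C@H](OC(=O)/C(C)=C\C)C[C@H](C)[C@]1(O)C[C@@H](O)C(C)=C1I | intermediate
24 | (3S,4R,6S)-2-acetoxy-3-formyl-6-[(1R)-1-hydroxy-2-iodo-3-methyl-4-oxocyclopent-2-en-1-yl]-2-methylheptan-4-yl (Z)-2-methylbut-2-enoate (cyclisation precursor) | O=C[C@H](C(C)(C)OC(C)=O)[C@H](OC(=O)/C(C)=C\C)C[C@H](C)[C@]1(O)CC(=O)C(C)=C1I | intermediate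
25 | alkenylchromium dichloride derived from 24 (CrCl2 unit on C5 in place of iodine) | O=C[C@H](C(C)(C)OC(C)=O)[C@H](OC(=O)/C(C)=C\C)C[C@H](C)[C@]1(O)CC(=O)C(C)=C1[Cr](Cl)Cl | intermediate
26 | (1R,6R,7S,8R,10S)-11-acetoxy-1,6-dihydroxy-3-oxoguai-4-en-8-yl (Z)-2-methylbut-2-enoate, CNP0273287.1 | C/C=C(/C)C(=O)O[C@@H]1C[C@H](C)[C@]2(O)CC(=O)C(C)=C2[C@H](O)[C@@H]1C(C)(C)OC(C)=O | target

Total step count: 15. Longest linear sequence: 14 steps (steps 1–6 and 8–15, from 1 to 26); step 7 is a one-step side branch.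

Steps most likely to fail

Step 15. The low-valent metals may reduce the iodoenone (loss of iodine, reduction of the enone) or the aldehyde may lose an acyloxy group by β-elimination before the ring closes. The fallback closes the ring while C3 is still a silyl ether and oxidises C3 last. It sets out from 22: CSA in MeOH at 0 °C should cleave the primary silyl ether and the triethylsilyl ether but not the secondary allylic one, giving the diol with the C3 silyl ether intact F1. Dess–Martin oxidation gives the corresponding C6 aldehyde F2, whose iodide is now an ordinary cycloalkenyl iodide. CrCl2 with catalytic NiCl2 closes the seven-membered ring under the same Felkin–Anh control to the bicyclic C3 silyl ether F3, and HF·pyridine frees the C3 hydroxyl to give the bicyclic triol F4. TEMPO with PhI(OAc)2 should oxidise the unhindered cyclopentenyl carbinol in preference to the C6 carbinol, which is flanked by C7 and its acetoxyisopropyl group, and the route is rejoined at 26.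

Step 3. The chair-like crotyl transfer may not distinguish well enough between the two carbonyl faces or between the two ring arms, so that C1 or C10 epimers dilute 6. The fallback sets C10 on a ring instead and sets out from 4. The alkenylmagnesium reagent made from ethyl (Z)-3-iodobut-2-enoate and i-PrMgCl·LiCl (THF, −40 °C) adds to the ketone anti to the silyloxy group and lactonises to the spirobutenolide F5. Copper hydride conjugate reduction (Cu(OAc)2 cat., 1,2-bis(diphenylphosphino)benzene, polymethylhydrosiloxane, t-BuOH, toluene) should deliver hydride to C10 from the lactone face remote from the iodoalkenyl arm, giving the saturated spirolactone F6 with the C10 methyl group cis to that arm, as the target requires. Aminolysis with MeNH(OMe)·HCl and Me2AlCl opens the lactone to the hydroxy Weinreb amide F7, TESOTf with 2,6-lutidine gives its triethylsilyl ether F8, and diisobutylaluminium hydride at −78 °C returns to the route at 10.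

Step 8. The boron enolate may lose the silyloxy group by β-elimination, or the syn selectivity may erode with this functionalised donor. The fallback carries C6 as a vinyl group and sets out from 10 and 12. Acylation of 12 with (E)-but-2-enoyl chloride gives the crotonyl imide F9. Its boron dienolate (Bu2BOTf, Et3N) reacts with 10 at the α-carbon in the same Evans syn sense to give the α-vinyl aldol adduct F10. Methanolysis with MeOMgBr gives the methyl ester F11, and MeMgBr with CeCl3 gives the vinyl diol F12. Ozonolysis of the terminal alkene with NaBH4 work-up gives the triol F13 (the tetrasubstituted iodoalkene should react far more slowly), and TBSCl with imidazole silylates the primary hydroxyl selectively, rejoining the route at 18.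

Further compounds
F1 | step 15 | (3S,4R,6S)-2-acetoxy-6-[(1R,4R)-4-(tert-butyldimethylsilyloxy)-1-hydroxy-2-iodo-3-methylcyclopent-2-en-1-yl]-3-(hydroxymethyl)-2-methylheptan-4-yl (Z)-2-methylbut-2-enoate | OC[C@H](C(C)(C)OC(C)=O)[C@H](OC(=O)/C(C)=C\C)C[C@H](C)[C@]1(O)C[C@@H](O[Si](C)(C)C(C)(C)C)C(C)=C1I
F2 | step 15 | (3S,4R,6S)-2-acetoxy-6-[(1R,4R)-4-(tert-butyldimethylsilyloxy)-1-hydroxy-2-iodo-3-methylcyclopent-2-en-1-yl]-3-formyl-2-methylheptan-4-yl (Z)-2-methylbut-2-enoate | O=C[C@H](C(C)(C)OC(C)=O)[C@H](OC(=O)/C(C)=C\C)C[C@H](C)[C@]1(O)C[C@@H](O[Si](C)(C)C(C)(C)C)C(C)=C1I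
F3 | step 15 | (1R,3R,6R,7S,8R,10S)-11-acetoxy-3-(tert-butyldimethylsilyloxy)-1,6-dihydroxyguai-4-en-8-yl (Z)-2-methylbut-2-enoate | C/C=C(/C)C(=O)O[C@@H]1C[C@H](C)[C@]2(O)C[C@@H](O[Si](C)(C)C(C)(C)C)C(C)=C2[C@H](O)[C@@H]1C(C)(C)OC(C)=O
F4 | step 15 | (1R,3R,6R,7S,8R,10S)-11-acetoxy-1,3,6-trihydroxyguai-4-en-8-yl (Z)-2-methylbut-2-enoate | C/C=C(/C)C(=O)O[C@@H]1C[C@H](C)[C@]2(O)C[C@@H](O)C(C)=C2[C@H](O)[C@@H]1C(C)(C)OC(C)=O
F5 | step 3 | (5R,8R)-8-(tert-butyldimethylsilyloxy)-6-iodo-4,7-dimethyl-1-oxaspiro[4.4]nona-3,6-dien-2-one | CC1=CC(=O)O[C@]12C[C@@H](O[Si](C)(C)C(C)(C)C)C(C)=C2I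
F6 | step 3 | (4S,5R,8R)-8-(tert-butyldimethylsilyloxy)-6-iodo-4,7-dimethyl-1-oxaspiro[4.4]non-6-en-2-one | C[C@H]1CC(=O)O[C@]12C[C@@H](O[Si](C)(C)C(C)(C)C)C(C)=C2I
F7 | step 3 | (3S)-3-[(1R,4R)-4-(tert-butyldimethylsilyloxy)-1-hydroxy-2-iodo-3-methylcyclopent-2-en-1-yl]-N-methoxy-N-methylbutanamide | CON(C)C(=O)C[C@H](C)[C@]1(O)C[C@@H](O[Si](C)(C)C(C)(C)C)C(C)=C1I
F8 | step 3 | (3S)-N-methoxy-N-methyl-3-(ring unit A)butanamide | CON(C)C(=O)C[C@H](C)[C@]1(O[Si](CC)(CC)CC)C[C@@H](O[Si](C)(C)C(C)(C)C)C(C)=C1I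
F9 | step 8 | (S)-4-benzyl-3-[(E)-but-2-enoyl]oxazolidin-2-one | C/C=C/C(=O)N1[C@@H](Cc2ccccc2)COC1=O
F10 | step 8 | (S)-4-benzyl-3-[(2S,3R,5S)-2-ethenyl-3-hydroxy-5-(ring unit A)hexanoyl]oxazolidin-2-one | C=C[C@H](C(=O)N1[C@@H](Cc2ccccc2)COC1=O)[C@H](O)C[C@H](C)[C@]1(O[Si](CC)(CC)CC)C[C@@H](O[Si](C)(C)C(C)(C)C)C(C)=C1I
F11 | step 8 | methyl (2S,3R,5S)-2-ethenyl-3-hydroxy-5-(ring unit A)hexanoate | C=C[C@H](C(=O)OC)[C@H](O)C[C@H](C)[C@]1(O[Si](CC)(CC)CC)C[C@@H](O[Si](C)(C)C(C)(C)C)C(C)=C1I
F12 | step 8 | (3S,4R,6S)-3-ethenyl-2-methyl-6-(ring unit A)heptane-2,4-diol | C=C[C@H](C(C)(C)O)[C@H](O)C[C@H](C)[C@]1(O[Si](CC)(CC)CC)C[C@@H](O[Si](C)(C)C(C)(C)C)C(C)=C1I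
F13 | step 8 | (3S,4R,6S)-3-(hydroxymethyl)-2-methyl-6-(ring unit A)heptane-2,4-diol | OC[C@H](C(C)(C)O)[C@H](O)C[C@H](C)[C@]1(O[Si](CC)(CC)CC)C[C@@H](O[Si](C)(C)C(C)(C)C)C(C)=C1I
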